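Start from 0.0172 /h: this is my reading of what the starting material loses with the catalyst subtracted away, the background constant. Here is the flask you asked about, with the runs so far.

| setting | summer | midnight | dawn | winter | noon |
|---|---|---|---|---|---|
| starting material | 0.600 M | 0.600 M | 0.900 M | 0.600 M | 0.200 M |
| partner | 0.900 M | 0.900 M | 0.900 M | 0.900 M | 0.900 M |
| catalyst | 0.0600 M | 0.0600 M | 0.0600 M | 0.120 M | 0.0300 M |
| target |  | 0.300 M |  |  |  |
| time |  |  |  |  | 52 h |

- summer run (time / h: [starting material] / M): 2.3: 0.562; 7.0: 0.485; 13: 0.410; 21: 0.343; 30: 0.283; 41: 0.232; 52: 0.191
- midnight run (time / h: [starting material] / M): 2.3: 0.556; 7.0: 0.491; 13: 0.413; 21: 0.341; 30: 0.292; 41: 0.235; 52: 0.189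
- dawn run (time / h: [starting material] / M): 2.3: 0.838; 7.0: 0.745; 13: 0.643; 21: 0.542; 30: 0.440; 41: 0.365; 52: 0.295
- winter run (time / h: [starting material] / M): 2.3: 0.556; 7.0: 0.459; 13: 0.362; 21: 0.289; 30: 0.240; 41: 0.194; 52: 0.149

(standard deviation of a reading: 0.005 M)

- apparent order in [starting material] of the starting rate, round the charge of the summer run (the rate where two percent of its starting material have turned into target) (one fixed amount of target, the same in the runs compared)
- apparent order in [catalyst] of the starting rate, round the charge of the summer run (the rate where two percent of its starting material have turned into target)
- starting material in the noon run at 52 h, as a share of the starting material charged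

- Overall: starting material + partner -> target, with catalyst as catalyst.
- Constant volume, constant temperature.
- Bound and free are read together.
- "The second partner" is partner.
- An order is taken over about fifteen percent of the charge, up and down.

Your forecast gives 0.75 (range 0.5 to 0.95) for the order in [starting material], 0.4 (range 0.2 to 0.65) for the order in [catalyst], and 32% (range 23% to 45%) for the noon run, holding that twice the catalyst “raises the early rate only about 1.27-fold”.

Reckon it my way. Define a run's loss constant as the logarithm of charge over last reading, divided by that time. The summer run gives 0.0220 /h and the winter run, with twice the [catalyst], gives 0.0268 /h. Suppose the catalysed part is proportional to [catalyst], and subtract that step once from the summer value. This makes the order in [catalyst] one, by supposition and not by reading, and there I part from the forecast.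

Averaged up to the last reading, the catalysed part is then a correction, 0.00478 /h in the summer run, smaller than the background. The midnight run ends at 0.189 M against 0.191 M in the summer run, so I give added target no term. The dawn run has 0.0215 /h, which gives an order in [starting material] near 0.691, a soft reading through the scatter. Scaled to the noon charge, the correction is 0.00335 /h, so I commit to 34.3% left, close to the forecast.

The flask gives 0.51 and 1.0 for the orders, and the noon run keeps 32.9%.

    catalyst + starting material ⇌ catalyst-substrate complex, settled at all times (1.950 /M)
    catalyst-substrate complex + partner ⇌ ternary complex, settled at all times (0.1880 /M)
    ternary complex → target + catalyst (1.955 /h)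
    partner → lost reagent (0.05184 /h)
    starting material → decomposed substrate (0.01742 /h)

The winter run's target rate stands at 2.0 times the summer run's, at the same amount made. On the noon run, the background constant by itself reckons to 40.8% left, so the flask's figure asks for a correction of 0.00413 /h, against my 0.00335 /h. On the winter run, the background near the charge reckons to 0.0103 M/h beside a target rate of 0.017 M/h, so target takes about 62.7% of that early loss.

The earlier runs and the new flask stem from a simulated flask on assumed constants; the scatter is artificial.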